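The target is a twofold-symmetric bis(aryl)methane. Each inner ring A carries, at C6 next to the bridging CH2, a CH2–CH2 chain that ends at C1 of a guaiacyl ring B, and the key step exploits these two identical C6(ring A)–CH2–CH2–C1(ring B) links. Both carbon–carbon bonds of each ethylene unit are disconnected. In one operation each aryl boronate becomes a vinyl ate complex, and an aryl–palladium species triggers the 1,2-shift of C6 from boron to carbon while ring B is attached at the terminal carbon, so four skeletal bonds form together. The precursor is the silyl-protected bis(pinacol boronate) 9; the partners are vinyllithium 15 and guaiacyl triflate 13.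

Key step: step 8

Remark on the chemistry: ring A is numbered C1 (bridging CH2), C2 (OMe), C4 (OH), C6 (chain); ring B is numbered C1 (chain), C3 (OMe), C4 (OH). The target is achiral. The two boron-bearing centres of 17 are drawn (S,S) for definiteness; their sense depends on the ligand enantiomer and is immaterial, because both become CH2 in step 9. Vinyllithium is prepared halide-free rather than bought, and the boronates are installed by bromine–lithium exchange rather than by palladium catalysis.

Step 1
Reactants: 1 3-bromo-5-methoxyphenol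
Product: 2 (3-bromo-5-methoxyphenoxy)triisopropylsilane
Conditions: iPr3SiCl, imidazole, DMF, rt
Reagents that add atoms: chlorotriisopropylsilane, CC(C)[Si](Cl)(C(C)C)C(C)C
Why: Imidazole-promoted O-silylation of a phenol should give a bulky silyl ether that survives organolithiums and acid and shields both ring positions flanking it.

Step 2
Reactants: 2 (3-bromo-5-methoxyphenoxy)triisopropylsilane (2.1 equiv); 3 ethyl formate (1 equiv)
Product: 6 bis[2-bromo-6-methoxy-4-(triisopropylsilyloxy)phenyl]methanol, via aryllithium 4 (not isolated), via aldehyde 5 (not isolated)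
Conditions: LiN(iPr)2, THF, −78 °C; HCO2Et, −78 °C; aq NH4Cl added cold
Reagents that add atoms: none
Why: Directed ortho-lithiation should remove the proton flanked by Br and OMe (the most acidic one, while both positions next to the silyl ether are shielded), the ortho-bromoaryllithium should persist at −78 °C without LiBr loss, and twofold addition to the formate ester through aldehyde 5 is the classical route to a symmetrical diarylmethanol, whose carbinol carbon is not stereogenic because the two aryl groups are identical.

Step 3
Reactants: 6 bis[2-bromo-6-methoxy-4-(triisopropylsilyloxy)phenyl]methanol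
Product: 7 bis[2-bromo-6-methoxy-4-(triisopropylsilyloxy)phenyl]methane
Conditions: Et3SiH, CF3CO2H, CH2Cl2, 0 °C to rt
Reagents that add atoms: none
Why: Ionic hydrogenation should work because acid ionises the carbinol to a diarylmethyl cation stabilised by the ortho-methoxy and para-silyloxy groups of both rings and Et3SiH delivers hydride, while aryl bromides and aryl triisopropylsilyl ethers tolerate the conditions.

Step 4
Reactants: 7 bis[2-bromo-6-methoxy-4-(triisopropylsilyloxy)phenyl]methane
Product: 9 bis[2-methoxy-6-(4,4,5,5-tetramethyl-1,3,2-dioxaborolan-2-yl)-4-(triisopropylsilyloxy)phenyl]methane, via dilithio species 8 (not isolated)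
Conditions: n-BuLi (2.2 equiv), THF, −78 °C; iPrOBpin (3 equiv), −78 °C to rt; aq NH4Cl
Reagents that add atoms: 2-isopropoxy-4,4,5,5-tetramethyl-1,3,2-dioxaborolane, CC(C)OB1OC(C)(C)C(C)(C)O1
Why: Twofold bromine–lithium exchange should outrun deprotonation of the diarylmethane CH2 at −78 °C and the dilithio species is trapped at boron by the alkoxy boronate (lithiation–borylation), which avoids a palladium-mediated ring-to-ring coupling to a fluorene that a 2,2'-dibromodiarylmethane could undergo after a first catalytic borylation.

Step 5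
Reactants: 10 O-benzylvanillin (4-benzyloxy-3-methoxybenzaldehyde)
Product: 12 4-(benzyloxy)-3-methoxyphenol, via aryl formate 11 (not isolated)
Conditions: mCPBA, CH2Cl2, rt; aq NaHCO3 wash; then K2CO3 (cat.), MeOH, rt
Reagents that add atoms: 3-chloroperoxybenzoic acid, OOC(=O)c1cccc(Cl)c1
Why: In this Baeyer–Villiger (Dakin-type) oxidation the electron-rich aryl group migrates to oxygen and the resulting formate ester is cleaved by methanolysis, leaving the benzyl ether untouched.

Step 6
Reactants: 12 4-(benzyloxy)-3-methoxyphenol
Product: 13 4-(benzyloxy)-3-methoxyphenyl trifluoromethanesulfonate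
Conditions: Tf2O, pyridine, CH2Cl2, 0 °C
Reagents that add atoms: trifluoromethanesulfonic anhydride, FC(F)(F)S(=O)(=O)OS(=O)(=O)C(F)(F)F
Why: O-Sulfonylation of the phenol should give the aryl triflate, whose non-coordinating leaving group keeps palladium cationic in the key step.

Step 7
Reactants: 14 tetravinylstannane
Product: 15 vinyllithium
Conditions: n-BuLi (4 equiv), pentane, rt, argon; precipitate filtered, washed with pentane, dissolved in THF and titrated
Reagents that add atoms: n-butyllithium, [Li]CCCC
Why: Tin–lithium exchange is driven by precipitation of vinyllithium from pentane and delivers a halide-free reagent, which matters because lithium halides would inhibit the palladium cycle of step 8.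

Step 8
Reactants: 9 bis[2-methoxy-6-(4,4,5,5-tetramethyl-1,3,2-dioxaborolan-2-yl)-4-(triisopropylsilyloxy)phenyl]methane; 15 vinyllithium (2.05 equiv); 13 4-(benzyloxy)-3-methoxyphenyl trifluoromethanesulfonate (2.4 equiv)
Product: 17 (S,S)-bis{2-[2-(4-benzyloxy-3-methoxyphenyl)-1-(4,4,5,5-tetramethyl-1,3,2-dioxaborolan-2-yl)ethyl]-6-methoxy-4-(triisopropylsilyloxy)phenyl}methane, via bis(vinyl boronate) ate complex 16 (not isolated)
Conditions: 15, THF, 0 °C to rt; then Pd(OAc)2 (5 mol%), enantiopure MandyPhos ligand (1,1'-bis(diphenylphosphino)-2,2'-bis[α-(dimethylamino)benzyl]ferrocene, 6 mol%), 13, THF, 60 °C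
Reagents that add atoms: none
Why: Vinyllithium adds to each trigonal boron of 9 to give the bis(vinyl) ate complex 16; oxidative addition of 13 to zerovalent palladium gives a cationic aryl–palladium species that binds the vinyl group, C6 of ring A then migrates anti from boron to the α-carbon as palladium bonds to the β-carbon, and reductive elimination attaches C1 of ring B there. The closest known reaction type is the palladium-catalysed conjunctive cross-coupling of aryl boronic ester–vinyllithium ate complexes with aryl triflates, applied here at two boron centres of one molecule. No ring is closed. Each boron-bearing benzylic stereocentre is set during the metallate shift under control of the enantiopure bisphosphine on palladium, so both arms should react with the same sense and the homochiral isomer (drawn S,S; the antipodal ligand would give R,R) should predominate, though any isomer serves because both centres are erased in step 9. The step needs 1,2-diarylation in preference to direct Suzuki transfer of aryl or vinyl from boron: the wide-bite-angle bisphosphine, the triflate leaving group and halide-free 15 keep palladium cationic and alkene-bound, and the α-carbon, still bearing boron after the shift, cannot accept a second aryl group. In the substrate each boron has only one ortho substituent (the bridging CH2), the electron-rich ring A is a good migrating group, and the silyl and benzyl ethers are inert to 15 and to palladium.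

Step 9
Reactants: 17 (S,S)-bis{2-[2-(4-benzyloxy-3-methoxyphenyl)-1-(4,4,5,5-tetramethyl-1,3,2-dioxaborolan-2-yl)ethyl]-6-methoxy-4-(triisopropylsilyloxy)phenyl}methane
Product: 18 bis{2-[2-(4-benzyloxy-3-methoxyphenyl)ethyl]-4-hydroxy-6-methoxyphenyl}methane
Conditions: Bu4NF·3H2O (6 equiv), THF, 60 °C; aq NH4Cl
Reagents that add atoms: none
Why: In this protodeboronation of a benzylic boronic ester, fluoride adds to boron and the ate complex releases the benzylic carbon, which is protonated by the water of hydration so that both stereocentres become CH2, while the same fluoride cleaves both aryl silyl ethers and the benzyl ethers stay intact.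

Step 10
Reactants: 18 bis{2-[2-(4-benzyloxy-3-methoxyphenyl)ethyl]-4-hydroxy-6-methoxyphenyl}methane
Product: 19 bis{4-hydroxy-2-[2-(4-hydroxy-3-methoxyphenyl)ethyl]-6-methoxyphenyl}methane (CNP0079383.0)
Conditions: H2 (1 atm), 10% Pd/C, EtOAc/MeOH, rt
Reagents that add atoms: none
Why: Catalytic hydrogenolysis of the two benzyl aryl ethers should leave the methyl ethers and the diarylmethane and diarylethane carbon skeleton intact and deliver the achiral target after filtration.

Compound list
1 | 3-bromo-5-methoxyphenol | COc1cc(O)cc(Br)c1 | starting material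
2 | (3-bromo-5-methoxyphenoxy)triisopropylsilane | COc1cc(O[Si](C(C)C)(C(C)C)C(C)C)cc(Br)c1 | intermediate
3 | ethyl formate | CCOC=O | starting material
4 | [2-bromo-6-methoxy-4-(triisopropylsilyloxy)phenyl]lithium | COc1cc(O[Si](C(C)C)(C(C)C)C(C)C)cc(Br)c1[Li] | intermediate (not isolated)
5 | 2-bromo-6-methoxy-4-(triisopropylsilyloxy)benzaldehyde | COc1cc(O[Si](C(C)C)(C(C)C)C(C)C)cc(Br)c1C=O | intermediate (not isolated)
6 | bis[2-bromo-6-methoxy-4-(triisopropylsilyloxy)phenyl]methanol | COc1cc(O[Si](C(C)C)(C(C)C)C(C)C)cc(Br)c1C(O)c1c(OC)cc(O[Si](C(C)C)(C(C)C)C(C)C)cc1Br | intermediate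
7 | bis[2-bromo-6-methoxy-4-(triisopropylsilyloxy)phenyl]methane | COc1cc(O[Si](C(C)C)(C(C)C)C(C)C)cc(Br)c1Cc1c(OC)cc(O[Si](C(C)C)(C(C)C)C(C)C)cc1Br | intermediate
8 | bis[2-lithio-6-methoxy-4-(triisopropylsilyloxy)phenyl]methane | COc1cc(O[Si](C(C)C)(C(C)C)C(C)C)cc([Li])c1Cc1c(OC)cc(O[Si](C(C)C)(C(C)C)C(C)C)cc1[Li] | intermediate (not isolated)
9 | bis[2-methoxy-6-(4,4,5,5-tetramethyl-1,3,2-dioxaborolan-2-yl)-4-(triisopropylsilyloxy)phenyl]methane | COc1cc(O[Si](C(C)C)(C(C)C)C(C)C)cc(B2OC(C)(C)C(C)(C)O2)c1Cc1c(OC)cc(O[Si](C(C)C)(C(C)C)C(C)C)cc1B1OC(C)(C)C(C)(C)O1 | intermediate (key-step precursor)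
10 | O-benzylvanillin | COc1cc(C=O)ccc1OCc1ccccc1 | starting material
11 | 4-(benzyloxy)-3-methoxyphenyl formate | COc1cc(OC=O)ccc1OCc1ccccc1 | intermediate (not isolated)
12 | 4-(benzyloxy)-3-methoxyphenol | COc1cc(O)ccc1OCc1ccccc1 | intermediate
13 | 4-(benzyloxy)-3-methoxyphenyl trifluoromethanesulfonate | COc1cc(OS(=O)(=O)C(F)(F)F)ccc1OCc1ccccc1 | intermediate (key-step precursor)
14 | tetravinylstannane | C=C[Sn](C=C)(C=C)C=C | starting material
15 | vinyllithium | [Li]C=C | intermediate (key-step precursor)
16 | dilithium bis(vinyl) ate complex of 9 | COc1cc(O[Si](C(C)C)(C(C)C)C(C)C)cc([B-]2(C=C)OC(C)(C)C(C)(C)O2)c1Cc1c(OC)cc(O[Si](C(C)C)(C(C)C)C(C)C)cc1[B-]1(C=C)OC(C)(C)C(C)(C)O1.[Li+].[Li+] | intermediate (not isolated)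
17 | (S,S)-bis{2-[2-(4-benzyloxy-3-methoxyphenyl)-1-(4,4,5,5-tetramethyl-1,3,2-dioxaborolan-2-yl)ethyl]-6-methoxy-4-(triisopropylsilyloxy)phenyl}methane | COc1cc(O[Si](C(C)C)(C(C)C)C(C)C)cc([C@H](Cc2ccc(OCc3ccccc3)c(OC)c2)B2OC(C)(C)C(C)(C)O2)c1Cc1c(OC)cc(O[Si](C(C)C)(C(C)C)C(C)C)cc1[C@H](Cc1ccc(OCc2ccccc2)c(OC)c1)B1OC(C)(C)C(C)(C)O1 | intermediate (key-step product)
18 | bis{2-[2-(4-benzyloxy-3-methoxyphenyl)ethyl]-4-hydroxy-6-methoxyphenyl}methane | COc1cc(O)cc(CCc2ccc(OCc3ccccc3)c(OC)c2)c1Cc1c(OC)cc(O)cc1CCc1ccc(OCc2ccccc2)c(OC)c1 | intermediate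
19 | bis{4-hydroxy-2-[2-(4-hydroxy-3-methoxyphenyl)ethyl]-6-methoxyphenyl}methane | COc1cc(CCc2cc(O)cc(OC)c2Cc2c(CCc3ccc(O)c(OC)c3)cc(O)cc2OC)ccc1O | target

Total step count: 10. Longest linear sequence: 7 steps (1, 2, 3, 4, 8, 9, 10).

Steps most likely to fail

Step 8. Crowding and charge build-up may keep the second boron from forming its ate complex beside the first, or direct transmetalation may outrun the metallate shift, so that only one arm couples or aryl–aryl Suzuki products form. The fallback sets out from dibromide 7 and aldehyde 10 and returns to the route at target 19. Wittig methylenation of 10 (Ph3PCH3Br, KOtBu, THF) should give 1-(benzyloxy)-4-ethenyl-2-methoxybenzene F1. A twofold Mizoroki–Heck reaction of 7 with F1 (Pd(OAc)2, P(t-Bu)3·HBF4, Cy2NMe, dioxane, 100 °C) should give bis{2-[(E)-2-(4-benzyloxy-3-methoxyphenyl)ethenyl]-6-methoxy-4-(triisopropylsilyloxy)phenyl}methane F2. Bu4NF in THF should then free the two inner phenols to give bis{2-[(E)-2-(4-benzyloxy-3-methoxyphenyl)ethenyl]-4-hydroxy-6-methoxyphenyl}methane F3. Hydrogenation over Pd/C should saturate both alkenes and cleave both benzyl ethers, giving 19.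

Step 9. Carbon–boron cleavage of the secondary benzylic boronates may stall once the silyl ethers have been converted into phenoxides, leaving partly deborylated material. The fallback sets out from 17 and returns at 19. Oxidation with H2O2 and aq NaOH in THF at 0 °C should replace both boron atoms by hydroxyl with retention, giving (S,S)-bis{2-[2-(4-benzyloxy-3-methoxyphenyl)-1-hydroxyethyl]-6-methoxy-4-(triisopropylsilyloxy)phenyl}methane F4. Bu4NF in THF should remove the silyl ethers to give (S,S)-bis{2-[2-(4-benzyloxy-3-methoxyphenyl)-1-hydroxyethyl]-4-hydroxy-6-methoxyphenyl}methane F5. Hydrogenolysis (H2, Pd/C, AcOH, cat. HCl) should then remove both benzylic hydroxyl groups and both benzyl ethers, giving 19.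

Step 2. The ortho-bromoaryllithium may lose LiBr to an aryne before the second, hindered addition is complete, or the hemiacetal alkoxide from the first addition may collapse too slowly at −78 °C, so that the sequence stops after one aryl transfer. The fallback sets out from 2 and returns at 6, and separates the two bond formations. Lithiation of 2 as before and quenching with DMF should give aldehyde 5, now isolated. A second portion of aryllithium 4, transmetalated with MgBr2·OEt2 so that it can be warmed without LiBr loss, is added to 5 at −78 °C to 0 °C to give 6. This fallback makes no compound outside the list (F0).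

Further compounds
F1 | step 8 | 1-(benzyloxy)-4-ethenyl-2-methoxybenzene | COc1cc(C=C)ccc1OCc1ccccc1
F2 | step 8 | bis{2-[(E)-2-(4-benzyloxy-3-methoxyphenyl)ethenyl]-6-methoxy-4-(triisopropylsilyloxy)phenyl}methane | COc1cc(O[Si](C(C)C)(C(C)C)C(C)C)cc(/C=C/c2ccc(OCc3ccccc3)c(OC)c2)c1Cc1c(OC)cc(O[Si](C(C)C)(C(C)C)C(C)C)cc1/C=C/c1ccc(OCc2ccccc2)c(OC)c1
F3 | step 8 | bis{2-[(E)-2-(4-benzyloxy-3-methoxyphenyl)ethenyl]-4-hydroxy-6-methoxyphenyl}methane | COc1cc(O)cc(/C=C/c2ccc(OCc3ccccc3)c(OC)c2)c1Cc1c(OC)cc(O)cc1/C=C/c1ccc(OCc2ccccc2)c(OC)c1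
F4 | step 9 | (S,S)-bis{2-[2-(4-benzyloxy-3-methoxyphenyl)-1-hydroxyethyl]-6-methoxy-4-(triisopropylsilyloxy)phenyl}methane | COc1cc(O[Si](C(C)C)(C(C)C)C(C)C)cc([C@H](Cc2ccc(OCc3ccccc3)c(OC)c2)O)c1Cc1c(OC)cc(O[Si](C(C)C)(C(C)C)C(C)C)cc1[C@H](Cc1ccc(OCc2ccccc2)c(OC)c1)O
F5 | step 9 | (S,S)-bis{2-[2-(4-benzyloxy-3-methoxyphenyl)-1-hydroxyethyl]-4-hydroxy-6-methoxyphenyl}methane | COc1cc(O)cc([C@H](Cc2ccc(OCc3ccccc3)c(OC)c2)O)c1Cc1c(OC)cc(O)cc1[C@H](Cc1ccc(OCc2ccccc2)c(OC)c1)O
F0 | step 2 | none | none
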